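**Retrosynthetic overview**
- Target 12 has one trisubstituted-by-heteroatom edge in ring A: C1 (OMe), C2 (ether O to the 2-bromophenyl ring B) and C3 (Br) are contiguous, with further Br at C4 and C6 and H at C5. The route rests on this C1–C2–C3 triad.
- C1–OMe is traced back to phenol 11; the C4 and C6 bromines are traced back to phenol-directed bromination of 10, which is unmasked from acetate 9.
- Ring A, the only ring formed, comes from a Diels–Alder/CO2-loss union of 3-acetoxypyranone 7 with bromoalkynyl ether 5. Pyranone C3 becomes C1, the O-bearing alkyne carbon C2 and the CBr carbon C3, so the C1–C2 and C3–C4 bonds are made.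
- Alkyne 5 comes from 2-bromophenol 1 and tribromoethylene 2 (addition, then dehydrobromination); 7 comes from 3-hydroxypyranone 6. Ring B is bought intact.

Key step: step 4

Remark: ring A is numbered C1 (OMe), C2 (O-aryl), C3, C4 and C6 (Br), C5 (H). The target has no stereocentre. Lactone 8 is racemic and one enantiomer is written.

**Step 1**
Reactants: 1 2-bromophenol; 2 tribromoethylene
Product: 4 (E)-1-bromo-2-[(1,2-dibromoethenyl)oxy]benzene, via dibromoacetylene 3 (not isolated)
Conditions: K2CO3 (1.5 equiv), 2 added slowly, DMF, N2, 60 °C
Reagents that add atoms: none
Why: K2CO3 should dehydrobrominate tribromoethylene to dibromoacetylene 3, kept at low stationary concentration and never isolated, and the 2-bromophenoxide should add across it in anti fashion (nucleophilic vinylic substitution by elimination–addition, the bromine counterpart of the trichloroethylene route to 1,2-dichlorovinyl aryl ethers), so that O and H end up trans and the E alkene results.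

**Step 2**
Reactants: 4 (E)-1-bromo-2-[(1,2-dibromoethenyl)oxy]benzene
Product: 5 1-bromo-2-[(bromoethynyl)oxy]benzene
Conditions: LiN(SiMe3)2 (1.1 equiv), THF, −78 °C to 0 °C; cold neutral work-up, pentane solution used at once
Reagents that add atoms: none
Why: Base-induced dehydrobromination of a 1,2-dihalovinyl ether to a haloalkynyl ether (deprotonation at CHBr, then loss of bromide directly or by carbenoid 1,2-shift, both converging on 5), with a hindered amide base that, unlike an alkyllithium, should not exchange the aryl bromide of ring B.

**Step 3**
Reactants: 6 3-hydroxy-2H-pyran-2-one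
Product: 7 2-oxo-2H-pyran-3-yl acetate
Conditions: Ac2O, pyridine, 0 °C to rt
Reagents that add atoms: acetic anhydride, CC(=O)OC(C)=O
Why: Nucleophilic acyl substitution (O-acetylation) of the enolic hydroxyl, with pyridine as base and acyl-transfer catalyst, should proceed without touching the pyranone ring.

**Step 4**
Reactants: 5 1-bromo-2-[(bromoethynyl)oxy]benzene; 7 2-oxo-2H-pyran-3-yl acetate
Product: 9 3-bromo-2-(2-bromophenoxy)phenyl acetate, via bridged lactone 8 (not isolated)
Conditions: 7 (2 equiv), BHT (cat.), toluene, sealed tube, 110–140 °C
Reagents that add atoms: none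
Why: On heating, the electron-poor diene of pyranone 7 (C3=C4–C5=C6) and the donor-polarised alkyne of 5 should combine in an inverse-electron-demand [4+2] cycloaddition to give bridged lactone 8, which should lose CO2 by retro-[4+2] at the same temperature and so give the benzene ring directly, with no oxidant. The closest known reaction type is the Diels–Alder/decarboxylation benzannulation of 2-pyranones with heteroatom-substituted alkynes such as ynamines and alkynyl ethers. Ring A is closed intermolecularly as a six-membered carbocycle by two new C–C bonds, pyranone C3 to the aryloxy-bearing alkyne carbon (C1–C2 of ring A) and pyranone C6 to the bromine-bearing alkyne carbon (C4–C3), the second ring of 8 being only the transient CO2 bridge. No stereocentre survives: the two bridgehead centres of racemic 8, whose relative configuration is fixed by the bicycle, are erased on aromatisation. The selectivity needed is regiochemical, and it should be secured by the ether oxygen of 5, whose lone pair makes the CBr carbon the nucleophilic terminus that attacks the electrophilic C6 of the pyranone, while the cation-like O-bearing carbon pairs with C3, alpha to the lactone carbonyl, so that the aryloxy group ends next to the acetoxy group. The acetyl group tempers the donor ability of the C3 oxygen so the diene stays electron-poor, and it later unveils the phenol that steers the brominations.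

**Step 5**
Reactants: 9 3-bromo-2-(2-bromophenoxy)phenyl acetate
Product: 10 3-bromo-2-(2-bromophenoxy)phenol
Conditions: K2CO3 (0.2 equiv), MeOH, rt; dilute HCl work-up
Reagents that add atoms: none
Why: Base-catalysed transesterification (methanolysis) of the aryl acetate should release the phenol, since phenoxide is a good leaving group and the diaryl ether and aryl bromides are inert to these conditions.

**Step 6**
Reactants: 10 3-bromo-2-(2-bromophenoxy)phenol
Product: 11 3,4,6-tribromo-2-(2-bromophenoxy)phenol
Conditions: Br2 (2.05 equiv), CH2Cl2/AcOH, 0 °C to rt; aq Na2S2O3 quench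
Reagents that add atoms: bromine, BrBr
Why: Electrophilic aromatic bromination in which the free hydroxyl at C1, the strongest donor present, directs to its open ortho (C6) and para (C4) positions with reinforcement from the C3 bromine, whereas C5 is meta to the hydroxyl and ring B is activated only by the shared ether oxygen and deactivated by its own bromine.

**Step 7**
Reactants: 11 3,4,6-tribromo-2-(2-bromophenoxy)phenol
Product: 12 1,2,5-tribromo-3-(2-bromophenoxy)-4-methoxybenzene
Conditions: MeI (1.5 equiv), K2CO3 (1.5 equiv), DMF, rt
Reagents that add atoms: iodomethane, CI
Why: Williamson ether synthesis, in which the acidic tribromophenol is fully ionised by K2CO3 and the small SN2 electrophile MeI should alkylate the doubly ortho-substituted phenoxide oxygen.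

**Compound list**
1 | 2-bromophenol | Oc1ccccc1Br | starting material
2 | tribromoethylene (1,1,2-tribromoethene) | BrC=C(Br)Br | starting material
3 | dibromoacetylene (1,2-dibromoethyne) | BrC#CBr | intermediate
4 | (E)-1-bromo-2-[(1,2-dibromoethenyl)oxy]benzene | Br/C=C(/Br)Oc1ccccc1Br | intermediate
5 | 1-bromo-2-[(bromoethynyl)oxy]benzene | BrC#COc1ccccc1Br | intermediate
6 | 3-hydroxy-2H-pyran-2-one | O=c1occcc1O | starting material
7 | 2-oxo-2H-pyran-3-yl acetate (3-acetoxy-2H-pyran-2-one) | CC(=O)Oc1cccoc1=O | intermediate
8 | 7-bromo-8-(2-bromophenoxy)-3-oxo-2-oxabicyclo[2.2.2]octa-5,7-dien-4-yl acetate (racemic, one enantiomer written) | O=C1O[C@@H]2C=C[C@@]1(OC(C)=O)C(Oc3ccccc3Br)=C2Br | intermediate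
9 | 3-bromo-2-(2-bromophenoxy)phenyl acetate | CC(=O)Oc1cccc(Br)c1Oc1ccccc1Br | intermediate
10 | 3-bromo-2-(2-bromophenoxy)phenol | Oc1cccc(Br)c1Oc1ccccc1Br | intermediate
11 | 3,4,6-tribromo-2-(2-bromophenoxy)phenol | Oc1c(Br)cc(Br)c(Br)c1Oc1ccccc1Br | intermediate
12 | 1,2,5-tribromo-3-(2-bromophenoxy)-4-methoxybenzene | COc1c(Br)cc(Br)c(Br)c1Oc1ccccc1Br | target

**Step count**
Total steps: 7. Longest linear sequence: 6 (steps 1, 2, 4, 5, 6, 7).

**Steps most likely to fail**

Step 4. The cycloaddition may be too slow at temperatures the haloalkyne tolerates, so that thermal oligomerisation of 5 outruns it, or bonding may occur in the reversed orientation. The fallback sets out from 1 and comes back at 10, leaving the cycloaddition for a C–O bond construction. 2-Bromophenol 1 is condensed with commercial 3-bromo-2-fluorobenzaldehyde (O=Cc1cccc(Br)c1F; K2CO3, N,N-dimethylacetamide, 120 °C) in a nucleophilic aromatic substitution activated by the ortho formyl group, to give 3-bromo-2-(2-bromophenoxy)benzaldehyde F1. Baeyer–Villiger oxidation (mCPBA, CH2Cl2, rt), with migration of the oxygen-substituted aryl group, should give 3-bromo-2-(2-bromophenoxy)phenyl formate F2. Methanolysis (K2CO3 cat., MeOH) then returns phenol 10, and steps 6 and 7 follow unchanged.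

Step 2. The vinyl anion may expel 2-bromophenoxide instead of bromide, reverting towards dibromoacetylene, and the haloynol ether may oligomerise or hydrate during isolation. The fallback sets out from 4 and comes back at 5, replacing base-induced dehydrobromination by reduction followed by electrophilic bromination. Base-free reductive 1,2-debromination of 4 with activated Zn dust (THF, 0 °C to rt) should give the terminal ynol ether 1-bromo-2-(ethynyloxy)benzene F3, kept in cold solution. Bromination of its terminal C–H (N-bromosuccinimide, DBU, MeCN, 0 °C) then gives 5.

Step 1. The dibromoacetylene formed in the flask may be consumed by self-reaction faster than the hindered, weakly nucleophilic phenoxide adds, or adduct 4 may react on with a second phenoxide. The fallback sets out from 1 and comes back at 5, building the two-carbon unit by carbonyl olefination and bypassing 3 and 4. O-Formylation of 1 (formic acid, N,N'-dicyclohexylcarbodiimide, CH2Cl2, 0 °C) gives 2-bromophenyl formate F4. Corey–Fuchs-type dibromo-olefination of the formate carbonyl (CBr4, PPh3, Zn dust, CH2Cl2) should give 1-bromo-2-[(2,2-dibromoethenyl)oxy]benzene F5. Anti E2 loss of HBr (NaN(SiMe3)2, THF, −78 °C), in which the aryloxide cannot act as a leaving group, then gives 5.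

**Further compounds**
F1 | step 4 | 3-bromo-2-(2-bromophenoxy)benzaldehyde | O=Cc1cccc(Br)c1Oc1ccccc1Br
F2 | step 4 | 3-bromo-2-(2-bromophenoxy)phenyl formate | O=COc1cccc(Br)c1Oc1ccccc1Br
F3 | step 2 | 1-bromo-2-(ethynyloxy)benzene | C#COc1ccccc1Br
F4 | step 1 | 2-bromophenyl formate | O=COc1ccccc1Br
F5 | step 1 | 1-bromo-2-[(2,2-dibromoethenyl)oxy]benzene | BrC(Br)=COc1ccccc1Br
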